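**Plan**
Numbering: ring C1 (CH stereocentre) to C14. The side chain on C1 is C15(CH3)=C16H–C17H2–C18H=C19(CH3)2, C20 is the carboxyl carbon on C8, and the 14-membered carbocycle is the only ring.
Enabling feature: the chain on C1 is a skipped diene whose E-trisubstituted C15=C16 alkene bears CH3 on C15 and prenyl on C16. This is what syn addition of CH3 and a metal across a C1-ethynyl group leaves once the C16–metal bond is allylated.
Cuts, in order: C15–CH3 and C16–C17 (side chain off the finished ring); C7=C8 (ring opening); C8–C9; C10–C11 and C12–CH3; C4–C5; C3=C4. These lead back to the C3/C12 keto aldehyde obtained by ozonolysis of a 4-ethynyl-1-methylcyclohexene.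
Forward: the limonene skeleton is trimmed to a silyl-capped ethynylcyclohexene and its six-membered ring is opened. The C3 arm and then the C12 arm are grown, the 14-membered ring closes by intramolecular Horner–Wadsworth–Emmons olefination, the side chain is built last, and C20 is raised to the acid.
Stereochemistry: C1 (R) is C4 of (R)-limonene, bought as its 1,2-oxide, and none of its four bonds is ever broken. 3Z comes from an iodo-Wittig/Suzuki pair, 11E and 15E from syn methylalumination, and 7E from the phosphonate olefination.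

Key step: step 16

Remark on the chemistry: centres that vanish later (epoxide carbons, ozonide carbons, the phosphonate-bearing carbon C8) are carried as mixtures and drawn without configuration.
Convention: every partner that brings carbon atoms of the target is a numbered reactant, and the line on reagents lists only the other donors of atoms. Ring compounds are named with the numbering of the plan, which the Why lines also use.

Step 1
Reactants: 1 (+)-limonene 1,2-oxide, (4R)-1-methyl-4-(prop-1-en-2-yl)-7-oxabicyclo[4.1.0]heptane (commercial cis/trans mixture)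
Product: 3 1-[(3R)-6-methyl-7-oxabicyclo[4.1.0]heptan-3-yl]ethanone (epoxide diastereomers), via secondary ozonide 2 (not isolated)
Conditions: O3, CH2Cl2, −78 °C; then Me2S, −78 °C to rt
Reagents that add atoms: ozone, [O-][O+]=O
Why: Ozonolysis with reductive work-up cleaves the isopropenyl alkene, the only one present because the more electron-rich ring alkene of limonene is stored as its epoxide, and the neutral medium leaves the adjacent ring stereocentre (the future C1) untouched.

Step 2
Reactants: 3 1-[(3R)-6-methyl-7-oxabicyclo[4.1.0]heptan-3-yl]ethanone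
Product: 4 1-[(1R)-4-methylcyclohex-3-en-1-yl]ethanone [(R)-4-acetyl-1-methylcyclohexene]
Conditions: Zn, NaI, NaOAc, AcOH, 0 °C to rt
Reagents that add atoms: none
Why: Cornforth-type deoxygenation (opening to the iodohydrin, then zinc-induced reductive elimination) regenerates the ring alkene from both epoxide diastereomers, since a cyclohexene can only be cis, in an acetate buffer too mild to enolise the ketone.

Step 3
Reactants: 4 (R)-4-acetyl-1-methylcyclohexene
Product: 8 triisopropyl{[(1R)-4-methylcyclohex-3-en-1-yl]ethynyl}silane, via lithium enolate 5 (not isolated), via enol diethyl phosphate 6 (not isolated), via lithium acetylide 7 (not isolated)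
Conditions: LiN(i-Pr)2 (1.1 equiv), THF, −78 °C; ClP(O)(OEt)2, −78 °C to rt; LiN(i-Pr)2 (2.3 equiv), −78 °C to rt; i-Pr3SiCl, 0 °C to rt
Reagents that add atoms: chlorotriisopropylsilane, CC(C)[Si](Cl)(C(C)C)C(C)C
Why: In this enol phosphate route from a methyl ketone to a 1-alkyne the hindered amide base removes a methyl proton under kinetic control rather than the methine proton at the stereocentre, further base expels diethyl phosphate, and the acetylide is capped in the same flask with a bulky silyl group that hides this alkyne until step 11.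

Step 4
Reactants: 8 triisopropyl{[(1R)-4-methylcyclohex-3-en-1-yl]ethynyl}silane
Product: 10 (3R)-6-oxo-3-[(triisopropylsilyl)ethynyl]heptanal, via secondary ozonide 9 (not isolated)
Conditions: O3, CH2Cl2, −78 °C (Sudan red 7B as end-point dye); then Me2S, −78 °C to rt
Reagents that add atoms: ozone, [O-][O+]=O
Why: Ozone attacks the electron-rich trisubstituted alkene far faster than the hindered silylalkyne, so dye-controlled ozonolysis with reductive work-up opens the six-membered ring to the C3 aldehyde and the C12 methyl ketone with C1 untouched.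

Step 5
Reactants: 10 (3R)-6-oxo-3-[(triisopropylsilyl)ethynyl]heptanal; 11 ethyltriphenylphosphonium iodide
Product: 15 (5R,7Z)-8-iodo-5-[(triisopropylsilyl)ethynyl]non-7-en-2-one, via ethylidene ylide 12 (not isolated), via iodoethylphosphonium iodide 13 (not isolated), via iodoethylidene ylide 14 (not isolated)
Conditions: 11, n-BuLi, THF, rt; I2, −78 °C; NaN(SiMe3)2, −20 °C; then 10, −78 to −20 °C
Reagents that add atoms: iodine, II
Why: The Stork–Zhao-type Wittig reaction of the α-iodoethylidene ylide runs under kinetic control, should give the (Z)-2-iodoalk-2-ene with iodine cis to C2, and at low temperature takes the aldehyde in preference to the methyl ketone.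

Step 6
Reactants: 15 (5R,7Z)-8-iodo-5-[(triisopropylsilyl)ethynyl]non-7-en-2-one; 16 allyloxy(tert-butyl)dimethylsilane
Product: 18 (5R,7Z)-11-(tert-butyldimethylsilyloxy)-8-methyl-5-[(triisopropylsilyl)ethynyl]undec-7-en-2-one, via B-alkyl-9-BBN 17 (not isolated)
Conditions: 16, 9-BBN-H, THF, rt; then 15, PdCl2(dppf) (5 mol %), AsPh3, Cs2CO3, DMF/H2O, rt
Reagents that add atoms: none
Why: B-alkyl Suzuki–Miyaura coupling (anti-Markovnikov hydroboration of the allyl ether, oxidative addition of the C4–iodine bond to zerovalent palladium, base-assisted transmetalation, reductive elimination) joins C4 to C5 with retention, so that C2 and C5 end up cis (3Z), and it tolerates the ketone and both silyl groups.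

Step 7
Reactants: 18 (5R,7Z)-11-(tert-butyldimethylsilyloxy)-8-methyl-5-[(triisopropylsilyl)ethynyl]undec-7-en-2-one
Product: 22 (4Z,7R)-7-(but-3-ynyl)-1-(tert-butyldimethylsilyloxy)-4-methyl-9-(triisopropylsilyl)non-4-en-8-yne, via lithium enolate 19 (not isolated), via enol diethyl phosphate 20 (not isolated), via lithium acetylide 21 (not isolated)
Conditions: LiN(i-Pr)2 (1.1 equiv), THF, −78 °C; ClP(O)(OEt)2, −78 °C to rt; LiN(i-Pr)2 (2.3 equiv), −78 °C to rt; then H2O
Reagents that add atoms: none
Why: The same enol phosphate elimination is used, kinetic deprotonation now favouring the methyl over the C13 methylene side, so that the old methyl carbon becomes the terminal alkyne carbon C11 while silyl ether, capped alkyne and alkene are inert to the amide base.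

Step 8
Reactants: 22 (4Z,7R)-7-(but-3-ynyl)-1-(tert-butyldimethylsilyloxy)-4-methyl-9-(triisopropylsilyl)non-4-en-8-yne; 23 trimethylaluminium; 24 ethylene oxide
Product: 27 (3E,7R,9Z)-13-(tert-butyldimethylsilyloxy)-4,10-dimethyl-7-[(triisopropylsilyl)ethynyl]trideca-3,9-dien-1-ol, via alkenylalane 25 (not isolated), via lithium alanate 26 (not isolated)
Conditions: 23 (2.5 equiv), Cp2ZrCl2 (0.25 equiv), CH2Cl2, rt; volatiles removed, hexane extract; n-BuLi, 0 °C; 24, THF, 0 °C to rt; then H2O
Reagents that add atoms: none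
Why: Negishi zirconium-catalysed methylalumination adds CH3 to C12 and aluminium to C11 in a syn fashion and thus fixes 11E, the doubly shielded internal silylalkyne and the trisubstituted alkene should stay out, and the more nucleophilic alanate made with n-BuLi hands its alkenyl group to ethylene oxide with retention to bring in C10 and C9.

Step 9
Reactants: 27 (3E,7R,9Z)-13-(tert-butyldimethylsilyloxy)-4,10-dimethyl-7-[(triisopropylsilyl)ethynyl]trideca-3,9-dien-1-ol
Product: 28 tert-butyl{[(4Z,7R,10E)-13-iodo-4,10-dimethyl-7-[(triisopropylsilyl)ethynyl]trideca-4,10-dienyl]oxy}dimethylsilane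
Conditions: I2, PPh3, imidazole, CH2Cl2, 0 °C
Reagents that add atoms: iodine, II
Why: Appel-type iodination (Garegg–Samuelsson conditions) replaces the primary hydroxyl group by SN2 displacement of the oxyphosphonium ion under nearly neutral conditions that spare silyl ether, alkynylsilane and alkenes.

Step 10
Reactants: 28 tert-butyl{[(4Z,7R,10E)-13-iodo-4,10-dimethyl-7-[(triisopropylsilyl)ethynyl]trideca-4,10-dienyl]oxy}dimethylsilane; 29 triethyl phosphonoacetate
Product: 31 ethyl (5E,9R,11Z)-15-(tert-butyldimethylsilyloxy)-2-(diethoxyphosphoryl)-6,12-dimethyl-9-[(triisopropylsilyl)ethynyl]pentadeca-5,11-dienoate (epimers at the phosphonate carbon), via sodium phosphonoacetate 30 (not isolated)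
Conditions: 29 (excess), NaH, DMF, 0 °C; then 28, 50 °C
Reagents that add atoms: none
Why: SN2 alkylation of the soft sodium phosphonoacetate anion, used in excess to suppress double alkylation, with the primary iodide forms C8–C9 and installs the olefination handle, and the new centre at C8 disappears in step 13.

Step 11
Reactants: 31 ethyl (5E,9R,11Z)-15-(tert-butyldimethylsilyloxy)-2-(diethoxyphosphoryl)-6,12-dimethyl-9-[(triisopropylsilyl)ethynyl]pentadeca-5,11-dienoate
Product: 32 ethyl (5E,9R,11Z)-2-(diethoxyphosphoryl)-9-ethynyl-15-hydroxy-6,12-dimethylpentadeca-5,11-dienoate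
Conditions: Bu4NF (3 equiv), THF, 0 °C to rt
Reagents that add atoms: none
Why: Fluoride cleaves the O–Si and the alkynyl C–Si bond in one operation, driven by the strong Si–F bond, while the phosphonoacetate merely rests as its stabilised anion until work-up.

Step 12
Reactants: 32 ethyl (5E,9R,11Z)-2-(diethoxyphosphoryl)-9-ethynyl-15-hydroxy-6,12-dimethylpentadeca-5,11-dienoate
Product: 33 ethyl (5E,9R,11Z)-2-(diethoxyphosphoryl)-9-ethynyl-6,12-dimethyl-15-oxopentadeca-5,11-dienoate
Conditions: Dess–Martin periodinane, CH2Cl2, 0 °C to rt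
Reagents that add atoms: none
Why: Dess–Martin oxidation stops at the aldehyde under non-basic conditions, so the phosphonate is not triggered prematurely.

Step 13
Reactants: 33 ethyl (5E,9R,11Z)-2-(diethoxyphosphoryl)-9-ethynyl-6,12-dimethyl-15-oxopentadeca-5,11-dienoate
Product: 34 ethyl (1R,3Z,7E,11E)-1-ethynyl-4,12-dimethylcyclotetradeca-3,7,11-triene-8-carboxylate
Conditions: LiCl, DBU, MeCN, rt, slow addition of 33 (final about 1 mM)
Reagents that add atoms: none
Why: The intramolecular Horner–Wadsworth–Emmons reaction under Masamune–Roush conditions at high dilution closes the 14-membered ring at C7=C8, and reversible addition of the α-alkyl phosphonoacetate anion favours the enoate with C6 trans to the ester (7E), a geometry that sets the two ring branches cis and is easily accommodated.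

Step 14
Reactants: 34 ethyl (1R,3Z,7E,11E)-1-ethynyl-4,12-dimethylcyclotetradeca-3,7,11-triene-8-carboxylate
Product: 35 [(1R,3Z,7E,11E)-1-ethynyl-4,12-dimethylcyclotetradeca-3,7,11-trien-8-yl]methanol
Conditions: i-Bu2AlH (2.5 equiv), CH2Cl2, −78 °C
Reagents that add atoms: none
Why: i-Bu2AlH performs 1,2-reduction of the enoate to the allylic alcohol at low temperature, where hydroalumination of the terminal alkyne does not compete.

Step 15
Reactants: 35 [(1R,3Z,7E,11E)-1-ethynyl-4,12-dimethylcyclotetradeca-3,7,11-trien-8-yl]methanol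
Product: 36 (1R,3Z,7E,11E)-8-(tert-butyldimethylsilyloxymethyl)-1-ethynyl-4,12-dimethylcyclotetradeca-3,7,11-triene
Conditions: t-BuMe2SiCl, imidazole, DMF, rt
Reagents that add atoms: tert-butylchlorodimethylsilane, CC(C)(C)[Si](C)(C)Cl
Why: Imidazole-promoted silylation masks the hydroxyl group, which would otherwise become an allylic aluminium alkoxide able to ionise on palladium in the next step.

Step 16
Reactants: 36 (1R,3Z,7E,11E)-8-(tert-butyldimethylsilyloxymethyl)-1-ethynyl-4,12-dimethylcyclotetradeca-3,7,11-triene; 23 trimethylaluminium; 37 prenyl chloride (1-chloro-3-methylbut-2-ene)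
Product: 39 (1R,3Z,7E,11E)-8-(tert-butyldimethylsilyloxymethyl)-4,12-dimethyl-1-[(2E)-6-methylhepta-2,5-dien-2-yl]cyclotetradeca-3,7,11-triene, via alkenylalane 38 (not isolated)
Conditions: 23 (3 equiv), Cp2ZrCl2 (0.5 equiv), ClCH2CH2Cl, rt; then 37 (1.5 equiv), Pd(PPh3)4 (5 mol %), THF, 0 °C to rt
Reagents that add atoms: none
Why: Cp2ZrCl2 and AlMe3 form a methylzirconocene–aluminium species that delivers CH3 and metal to the same face of the C15≡C16 triple bond, CH3 to the internal carbon C15 and the metal, passed on to aluminium, to the terminal carbon C16, which gives the (E)-alkenylalane 38. Zerovalent palladium then ionises prenyl chloride to a 1,1-dimethyl-π-allyl complex of divalent palladium, the alkenyl group moves from aluminium to palladium with retention, and reductive elimination at the unsubstituted CH2 terminus makes C16–C17 and keeps C18=C19 out of conjugation. The closest known chemistry is the Negishi zirconium-catalysed methylalumination of 1-alkynes followed in the same flask by Pd(PPh3)4-catalysed coupling with allylic chlorides to give 1,4-dienes. The step closes no ring and creates no stereocentre; it fixes only the E geometry of C15=C16, a consequence of syn addition, and C1 keeps its configuration because nothing in the flask removes the propargylic hydrogen. The substrate secures the chemoselectivity: the ethynyl group is its only alkyne, the three trisubstituted ring alkenes do not carbometalate, C8 carries a silyl ether rather than an ester that AlMe3 would attack, and the bulky allylic silyl ether ionises on palladium far more slowly than the allylic chloride.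

Step 17
Reactants: 39 (1R,3Z,7E,11E)-8-(tert-butyldimethylsilyloxymethyl)-4,12-dimethyl-1-[(2E)-6-methylhepta-2,5-dien-2-yl]cyclotetradeca-3,7,11-triene
Product: 40 {(1R,3Z,7E,11E)-4,12-dimethyl-1-[(2E)-6-methylhepta-2,5-dien-2-yl]cyclotetradeca-3,7,11-trien-8-yl}methanol
Conditions: Bu4NF, THF, rt
Reagents that add atoms: none
Why: Fluoride-induced desilylation frees the allylic alcohol without touching the five alkenes.

Step 18
Reactants: 40 {(1R,3Z,7E,11E)-4,12-dimethyl-1-[(2E)-6-methylhepta-2,5-dien-2-yl]cyclotetradeca-3,7,11-trien-8-yl}methanol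
Product: 41 (1R,3Z,7E,11E)-4,12-dimethyl-1-[(2E)-6-methylhepta-2,5-dien-2-yl]cyclotetradeca-3,7,11-triene-8-carbaldehyde
Conditions: MnO2, CH2Cl2, rt
Reagents that add atoms: none
Why: MnO2 oxidises allylic alcohols selectively to enals, and the 7E geometry with C6 trans to the formyl group is also the thermodynamically preferred one.

Step 19
Reactants: 41 (1R,3Z,7E,11E)-4,12-dimethyl-1-[(2E)-6-methylhepta-2,5-dien-2-yl]cyclotetradeca-3,7,11-triene-8-carbaldehyde
Product: 42 (1R,3Z,7E,11E)-4,12-dimethyl-1-[(2E)-6-methylhepta-2,5-dien-2-yl]cyclotetradeca-3,7,11-triene-8-carboxylic acid (target)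
Conditions: NaClO2, NaH2PO4, 2-methyl-2-butene (large excess), t-BuOH/H2O, rt
Reagents that add atoms: sodium chlorite, [Na+].[O-]Cl=O
Why: Pinnick oxidation converts the enal into the acid without alkene isomerisation, the excess 2-methyl-2-butene intercepting hypochlorous acid before it can reach the trisubstituted alkenes.

**Compound list**
1 | (+)-limonene 1,2-oxide, (4R)-1-methyl-4-(prop-1-en-2-yl)-7-oxabicyclo[4.1.0]heptane | C=C(C)[C@H]1CC2OC2(C)CC1 | starting material
2 | secondary ozonide of 1 | CC3(OCOO3)[C@H]1CC2OC2(C)CC1 | intermediate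
3 | 1-[(3R)-6-methyl-7-oxabicyclo[4.1.0]heptan-3-yl]ethanone | CC(=O)[C@H]1CC2OC2(C)CC1 | intermediate
4 | 1-[(1R)-4-methylcyclohex-3-en-1-yl]ethanone | CC(=O)[C@H]1CC=C(C)CC1 | intermediate
5 | terminal lithium enolate of 4 | [Li]OC(=C)[C@H]1CC=C(C)CC1 | intermediate
6 | diethyl 1-[(1R)-4-methylcyclohex-3-en-1-yl]ethenyl phosphate | C=C(OP(=O)(OCC)OCC)[C@H]1CC=C(C)CC1 | intermediate
7 | lithium [(1R)-4-methylcyclohex-3-en-1-yl]acetylide | [Li]C#C[C@H]1CC=C(C)CC1 | intermediate
8 | triisopropyl{[(1R)-4-methylcyclohex-3-en-1-yl]ethynyl}silane | CC(C)[Si](C#C[C@H]1CC=C(C)CC1)(C(C)C)C(C)C | intermediate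
9 | secondary ozonide of 8 (6,7,8-trioxabicyclo[3.2.1]octane) | CC(C)[Si](C#C[C@H]1CC2OOC(C)(O2)CC1)(C(C)C)C(C)C | intermediate
10 | (3R)-6-oxo-3-[(triisopropylsilyl)ethynyl]heptanal | CC(C)[Si](C#C[C@H](CCC(C)=O)CC=O)(C(C)C)C(C)C | intermediate
11 | ethyltriphenylphosphonium iodide | CC[P+](c1ccccc1)(c1ccccc1)c1ccccc1.[I-] | starting material
12 | ethylidenetriphenylphosphorane | CC=P(c1ccccc1)(c1ccccc1)c1ccccc1 | intermediate
13 | (1-iodoethyl)triphenylphosphonium iodide | CC(I)[P+](c1ccccc1)(c1ccccc1)c1ccccc1.[I-] | intermediate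
14 | (1-iodoethylidene)triphenylphosphorane | CC(I)=P(c1ccccc1)(c1ccccc1)c1ccccc1 | intermediate
15 | (5R,7Z)-8-iodo-5-[(triisopropylsilyl)ethynyl]non-7-en-2-one | CC(C)[Si](C#C[C@H](CCC(C)=O)C/C=C(/C)I)(C(C)C)C(C)C | intermediate
16 | allyloxy(tert-butyl)dimethylsilane | C=CCO[Si](C)(C)C(C)(C)C | starting material
17 | 9-[3-(tert-butyldimethylsilyloxy)propyl]-9-borabicyclo[3.3.1]nonane | CC(C)(C)[Si](C)(C)OCCCB1C2CCCC1CCC2 | intermediate
18 | (5R,7Z)-11-(tert-butyldimethylsilyloxy)-8-methyl-5-[(triisopropylsilyl)ethynyl]undec-7-en-2-one | CC(C)[Si](C#C[C@H](CCC(C)=O)C/C=C(/C)CCCO[Si](C)(C)C(C)(C)C)(C(C)C)C(C)C | intermediate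
19 | terminal lithium enolate of 18 | CC(C)[Si](C#C[C@H](CCC(=C)O[Li])C/C=C(/C)CCCO[Si](C)(C)C(C)(C)C)(C(C)C)C(C)C | intermediate
20 | terminal enol diethyl phosphate of 18 | CC(C)[Si](C#C[C@H](CCC(=C)OP(=O)(OCC)OCC)C/C=C(/C)CCCO[Si](C)(C)C(C)(C)C)(C(C)C)C(C)C | intermediate
21 | lithium acetylide of 22 | CC(C)[Si](C#C[C@H](CCC#C[Li])C/C=C(/C)CCCO[Si](C)(C)C(C)(C)C)(C(C)C)C(C)C | intermediate
22 | (4Z,7R)-7-(but-3-ynyl)-1-(tert-butyldimethylsilyloxy)-4-methyl-9-(triisopropylsilyl)non-4-en-8-yne | CC(C)[Si](C#C[C@H](CCC#C)C/C=C(/C)CCCO[Si](C)(C)C(C)(C)C)(C(C)C)C(C)C | intermediate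
23 | trimethylaluminium | C[Al](C)C | starting material
24 | ethylene oxide | C1CO1 | starting material
25 | (E)-alkenyl(dimethyl)alane from 22 (Al on C11, CH3 on C12) | CC(C)[Si](C#C[C@H](CC/C(C)=C/[Al](C)C)C/C=C(/C)CCCO[Si](C)(C)C(C)(C)C)(C(C)C)C(C)C | intermediate
26 | lithium (E)-alkenyl(butyl)dimethylalanate from 25 | CC(C)[Si](C#C[C@H](CC/C(C)=C/[Al-](C)(C)CCCC)C/C=C(/C)CCCO[Si](C)(C)C(C)(C)C)(C(C)C)C(C)C.[Li+] | intermediate
27 | (3E,7R,9Z)-13-(tert-butyldimethylsilyloxy)-4,10-dimethyl-7-[(triisopropylsilyl)ethynyl]trideca-3,9-dien-1-ol | CC(C)[Si](C#C[C@H](CC/C(C)=C/CCO)C/C=C(/C)CCCO[Si](C)(C)C(C)(C)C)(C(C)C)C(C)C | intermediate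
28 | tert-butyl{[(4Z,7R,10E)-13-iodo-4,10-dimethyl-7-[(triisopropylsilyl)ethynyl]trideca-4,10-dienyl]oxy}dimethylsilane | CC(C)[Si](C#C[C@H](CC/C(C)=C/CCI)C/C=C(/C)CCCO[Si](C)(C)C(C)(C)C)(C(C)C)C(C)C | intermediate
29 | triethyl phosphonoacetate | CCOC(=O)CP(=O)(OCC)OCC | starting material
30 | sodium salt of triethyl phosphonoacetate | [Na+].CCOC(=O)[CH-]P(=O)(OCC)OCC | intermediate
31 | ethyl (5E,9R,11Z)-15-(tert-butyldimethylsilyloxy)-2-(diethoxyphosphoryl)-6,12-dimethyl-9-[(triisopropylsilyl)ethynyl]pentadeca-5,11-dienoate | CC(C)[Si](C#C[C@H](CC/C(C)=C/CCC(C(=O)OCC)P(=O)(OCC)OCC)C/C=C(/C)CCCO[Si](C)(C)C(C)(C)C)(C(C)C)C(C)C | intermediate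
32 | ethyl (5E,9R,11Z)-2-(diethoxyphosphoryl)-9-ethynyl-15-hydroxy-6,12-dimethylpentadeca-5,11-dienoate | C#C[C@H](CC/C(C)=C/CCC(C(=O)OCC)P(=O)(OCC)OCC)C/C=C(/C)CCCO | intermediate
33 | ethyl (5E,9R,11Z)-2-(diethoxyphosphoryl)-9-ethynyl-6,12-dimethyl-15-oxopentadeca-5,11-dienoate | C#C[C@H](CC/C(C)=C/CCC(C(=O)OCC)P(=O)(OCC)OCC)C/C=C(/C)CCC=O | intermediate
34 | ethyl (1R,3Z,7E,11E)-1-ethynyl-4,12-dimethylcyclotetradeca-3,7,11-triene-8-carboxylate | C#C[C@H]1C/C=C(/C)CC/C=C(/C(=O)OCC)CC/C=C(\C)CC1 | intermediate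
35 | [(1R,3Z,7E,11E)-1-ethynyl-4,12-dimethylcyclotetradeca-3,7,11-trien-8-yl]methanol | C#C[C@H]1C/C=C(/C)CC/C=C(/CO)CC/C=C(\C)CC1 | intermediate
36 | (1R,3Z,7E,11E)-8-(tert-butyldimethylsilyloxymethyl)-1-ethynyl-4,12-dimethylcyclotetradeca-3,7,11-triene | C#C[C@H]1C/C=C(/C)CC/C=C(/CO[Si](C)(C)C(C)(C)C)CC/C=C(\C)CC1 | intermediate
37 | prenyl chloride | CC(C)=CCCl | starting material
38 | (E)-alkenyl(dimethyl)alane from 36 (Al on C16, CH3 on C15) | C[Al](C)/C=C(\C)[C@H]1C/C=C(/C)CC/C=C(/CO[Si](C)(C)C(C)(C)C)CC/C=C(\C)CC1 | intermediate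
39 | (1R,3Z,7E,11E)-8-(tert-butyldimethylsilyloxymethyl)-4,12-dimethyl-1-[(2E)-6-methylhepta-2,5-dien-2-yl]cyclotetradeca-3,7,11-triene | CC(C)=CC/C=C(\C)[C@H]1C/C=C(/C)CC/C=C(/CO[Si](C)(C)C(C)(C)C)CC/C=C(\C)CC1 | intermediate
40 | {(1R,3Z,7E,11E)-4,12-dimethyl-1-[(2E)-6-methylhepta-2,5-dien-2-yl]cyclotetradeca-3,7,11-trien-8-yl}methanol | CC(C)=CC/C=C(\C)[C@H]1C/C=C(/C)CC/C=C(/CO)CC/C=C(\C)CC1 | intermediate
41 | (1R,3Z,7E,11E)-4,12-dimethyl-1-[(2E)-6-methylhepta-2,5-dien-2-yl]cyclotetradeca-3,7,11-triene-8-carbaldehyde | CC(C)=CC/C=C(\C)[C@H]1C/C=C(/C)CC/C=C(/C=O)CC/C=C(\C)CC1 | intermediate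
42 | (1R,3Z,7E,11E)-4,12-dimethyl-1-[(2E)-6-methylhepta-2,5-dien-2-yl]cyclotetradeca-3,7,11-triene-8-carboxylic acid | CC(C)=CC/C=C(\C)[C@H]1C/C=C(/C)CC/C=C(/C(=O)O)CC/C=C(\C)CC1 | target

**Step count**
Total steps: 19. Longest linear sequence: 19 steps (1 to 42). All other partners (11, 16, 23, 24, 29, 37) are purchased.

**Steps most likely to fail**

Step 13 (ring closure). Bimolecular olefination leading to dimers and oligomers may outrun cyclisation, and strain in the cyclic transition state may erode the preference for 7E. The fallback closes the same C7=C8 bond by alkene metathesis instead of carbonyl olefination. It sets out from 31.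
- Aqueous formaldehyde and K2CO3 turn the phosphonate into the 2-substituted acrylate F1.
- HF·pyridine frees the primary alcohol F2 while the alkynylsilane stays in place.
- Dess–Martin oxidation gives the aldehyde F3, and Ph3P=CH2 at −78 °C gives the terminal alkene F4.
- The second-generation Grubbs catalyst in dilute hot toluene should close the ring to the silyl-capped macrocyclic ester F5, the capped alkyne staying out of the metathesis.
- Bu4NF removes the cap, and the route is rejoined at 34.

Step 5 (Z-iodoolefination). Partial loss of iodine from the ylide, sluggish addition, leakage to the E isomer and base-induced aldol reactions of the keto aldehyde may all lower the throughput. The fallback builds the 3Z alkene by two stereoselective cross-couplings on a gem-dihaloalkene instead of a Wittig reaction. It sets out from 10.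
- PPh3 and CCl4 convert the aldehyde into the 1,1-dichloroalkene F6.
- Me2Zn with PdCl2(DPEphos) in DMF replaces selectively the chloride trans to the chain and gives the (Z)-chloroalkene F7.
- The alkylzinc iodide F8, made from commercial tert-butyl(3-iodopropoxy)dimethylsilane and zinc dust, replaces the remaining chloride with retention under Pd(t-Bu3P)2.
- This Negishi coupling returns to the route at 18.

Step 8 (methylalumination and epoxide opening). The capped alkyne may be drawn into carbometalation, butyl or methyl may transfer to the epoxide in place of the alkenyl group, and the supply of 22 depends on the regioselectivity of enolisation in step 7. The fallback makes the 11E alkene by ketone olefination and adds C9 with a hydroxymethyl anion equivalent. It sets out from 18, so step 7 is bypassed as well.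
- A Horner–Wadsworth–Emmons reaction with 29 and NaH gives the (E)-enoate F9, to be freed from its Z isomer by chromatography.
- i-Bu2AlH reduces it to the allylic alcohol F10.
- CBr4 and PPh3 give the allylic bromide F11.
- (i-PrO)Me2SiCH2MgCl with catalytic CuI couples at the primary carbon to give the homoallylic silane F12.
- Tamao oxidation (H2O2, KF, KHCO3) returns to the route at 27.

**Further compounds**
F1 | step 13 | ethyl (5E,9R,11Z)-15-(tert-butyldimethylsilyloxy)-6,12-dimethyl-2-methylidene-9-[(triisopropylsilyl)ethynyl]pentadeca-5,11-dienoate | CC(C)[Si](C#C[C@H](CC/C(C)=C/CCC(=C)C(=O)OCC)C/C=C(/C)CCCO[Si](C)(C)C(C)(C)C)(C(C)C)C(C)C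
F2 | step 13 | ethyl (5E,9R,11Z)-15-hydroxy-6,12-dimethyl-2-methylidene-9-[(triisopropylsilyl)ethynyl]pentadeca-5,11-dienoate | CC(C)[Si](C#C[C@H](CC/C(C)=C/CCC(=C)C(=O)OCC)C/C=C(/C)CCCO)(C(C)C)C(C)C
F3 | step 13 | ethyl (5E,9R,11Z)-6,12-dimethyl-2-methylidene-15-oxo-9-[(triisopropylsilyl)ethynyl]pentadeca-5,11-dienoate | CC(C)[Si](C#C[C@H](CC/C(C)=C/CCC(=C)C(=O)OCC)C/C=C(/C)CCC=O)(C(C)C)C(C)C
F4 | step 13 | ethyl (5E,9R,11Z)-6,12-dimethyl-2-methylidene-9-[(triisopropylsilyl)ethynyl]hexadeca-5,11,15-trienoate | CC(C)[Si](C#C[C@H](CC/C(C)=C/CCC(=C)C(=O)OCC)C/C=C(/C)CCC=C)(C(C)C)C(C)C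
F5 | step 13 | ethyl (1R,3Z,7E,11E)-4,12-dimethyl-1-[(triisopropylsilyl)ethynyl]cyclotetradeca-3,7,11-triene-8-carboxylate | CC(C)[Si](C#C[C@H]1C/C=C(/C)CC/C=C(/C(=O)OCC)CC/C=C(\C)CC1)(C(C)C)C(C)C
F6 | step 5 | (5R)-8,8-dichloro-5-[(triisopropylsilyl)ethynyl]oct-7-en-2-one | CC(C)[Si](C#C[C@H](CCC(C)=O)CC=C(Cl)Cl)(C(C)C)C(C)C
F7 | step 5 | (5R,7Z)-8-chloro-5-[(triisopropylsilyl)ethynyl]non-7-en-2-one | CC(C)[Si](C#C[C@H](CCC(C)=O)C/C=C(/C)Cl)(C(C)C)C(C)C
F8 | step 5 | [3-(tert-butyldimethylsilyloxy)propyl]zinc iodide | CC(C)(C)[Si](C)(C)OCCC[Zn]I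
F9 | step 8 | ethyl (2E,6R,8Z)-12-(tert-butyldimethylsilyloxy)-3,9-dimethyl-6-[(triisopropylsilyl)ethynyl]dodeca-2,8-dienoate | CC(C)[Si](C#C[C@H](CC/C(C)=C/C(=O)OCC)C/C=C(/C)CCCO[Si](C)(C)C(C)(C)C)(C(C)C)C(C)C
F10 | step 8 | (2E,6R,8Z)-12-(tert-butyldimethylsilyloxy)-3,9-dimethyl-6-[(triisopropylsilyl)ethynyl]dodeca-2,8-dien-1-ol | CC(C)[Si](C#C[C@H](CC/C(C)=C/CO)C/C=C(/C)CCCO[Si](C)(C)C(C)(C)C)(C(C)C)C(C)C
F11 | step 8 | tert-butyl{[(4Z,7R,10E)-12-bromo-4,10-dimethyl-7-[(triisopropylsilyl)ethynyl]dodeca-4,10-dienyl]oxy}dimethylsilane | CC(C)[Si](C#C[C@H](CC/C(C)=C/CBr)C/C=C(/C)CCCO[Si](C)(C)C(C)(C)C)(C(C)C)C(C)C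
F12 | step 8 | [(3E,7R,9Z)-13-(tert-butyldimethylsilyloxy)-4,10-dimethyl-7-[(triisopropylsilyl)ethynyl]trideca-3,9-dienyl](isopropoxy)dimethylsilane | CC(C)[Si](C#C[C@H](CC/C(C)=C/CC[Si](C)(C)OC(C)C)C/C=C(/C)CCCO[Si](C)(C)C(C)(C)C)(C(C)C)C(C)C
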